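Assumption: the target is the centrosymmetric, achiral (1α,2α,3β,4β) diastereomer, so racemic intermediates suffice; SMILES of chiral intermediates show one enantiomer of the racemate, and where a step gives two epimers the undefined centres are left open in the SMILES.

## Analysis of the target

The target has one carbocycle, a cyclobutane (ring carbons Ca, Cb, Cc, Cd in order). Ca and Cc each carry a 4-methoxy-2-oxo-2H-pyran-6-yl ring, and Cb and Cd each carry a 4-hydroxyphenyl ring. All four ring carbons are stereocentres: the two pyranones are trans to each other, the two aryl groups are trans to each other, and each pyranone is cis to one neighbouring aryl group and trans to the other. This is the head-to-tail (1α,2α,3β,4β) pattern; the molecule has a centre of inversion and is achiral, so only relative configuration has to be controlled. The sensitive parts are the pyranones (vinylogous lactones that open with hydroxide or alkoxide and make the Ca–H and Cc–H bonds vinylogously acidic), the free phenols, and the strained ring with its benzylic C–C bonds, which can cleave when a radical or cation sits on a ring carbon. The difficulty is stereochemical: four contiguous stereocentres on a four-membered ring must be set in an arrangement with two cis vicinal contacts, and two heteroaryl rings must end up on ring carbons without epimerising them. The centres fall into two classes: Cb and Cd are benzylic and fixed once the ring exists, whereas Ca and Cc lie α to carbonyl-type groups at every stage and can be corrected by equilibration. The strategy rests on the position of Cc between the two trans aryl-bearing carbons Cb and Cd: Cc can enter as a doubly nucleophilic malonate carbon between the two benzylic carbons of an open-chain anti-1,3-diaryl 1,3-bis-electrophile whose middle carbon is Ca.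

## Retrosynthetic reasoning

From 27 to 26. The last operation only uncovers the phenols. They are carried as benzyl ethers in 26 because these survive the whole pyranone construction and come off by hydrogenolysis, which a 4-methoxy-2-pyranone tolerates; a base-labile phenol protecting group would have to be removed under conditions that open the lactones.

From 26 to 22. Both pyranone rings are cut at once. In each, the lactone C2–O1 bond and the C5–C6 bond are disconnected, through the hydroxypyranone 25 and the bis(3,5-dioxo ester) 24, back to a carboxyl carbon on the cyclobutane (diacid 22). The four carbons that complete each heterocycle are delivered by a silylated acetoacetate dianion equivalent, a reagent that is consumed once per carboxyl group, so two molecules of it enter the product. The cut is placed there because the two heterocycles are identical, so the work is two-directional, and because acylation at a carboxyl carbon does not touch the ring stereocentres. The gain is that the whole stereochemical problem is confined to a cyclobutane-1,3-dicarboxylic acid. The forward sequence must acylate twice at hindered carbonyl groups without enolising them.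

From 22 to 20. No skeletal bond is cut; the relative configuration of Ca and Cc is traced back to an epimer mixture. In the diester 21 both carbons are α to an ester and can be equilibrated while Cb and Cd cannot, so the trans-1,3 relationship is assigned to a thermodynamic step with crystallisation, and the mixture 20 is an acceptable precursor. This removes any need to control Ca against Cc when the ring is made.

From 20 to 16. The benzyl groups of 20 come from the bis(aryl pivalate) diacid 18 by protecting-group exchange. The Ca carboxyl group of 18 is traced through the alcohol 17 to the benzyloxymethyl group of 16. Ca is carried at the alcohol oxidation level because a carbonyl group on Ca would put an acidic hydrogen next to both leaving groups of the ring-closure precursor and invite elimination; an ether does not.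

From 16 to 14. The carboxyl group on Cc of 16 is what remains of a malonate; the second ester of 14 is the extra activating group that made Cc a double nucleophile. Allyl esters are used so that this group can be removed under neutral, transition-metal-catalysed conditions that aryl esters survive; a halide-mediated dealkoxycarbonylation of methyl esters at high temperature would endanger them.

From 14 to 11 and 12 (key disconnection). The bonds Cc–Cb and Cc–Cd are cut. They are chosen because Cc is the one ring carbon bonded to both aryl-bearing carbons. Cutting there gives a one-carbon bis-nucleophile, 12, and a three-carbon bis-electrophile, 11, in which Cb and Cd are benzylic carbinol-derived carbons and Ca is the middle carbon. Each bond forms by SN2 with inversion, so the trans relationship of Cb and Cd is inherited from the anti relationship of the two mesylates. The middle carbon of 11 bears two like-configured arms and is not a stereocentre, so nothing has to be controlled at Ca; the two mesylates are diastereotopic, but both orders of substitution converge on 14. The forward reaction must achieve two clean inversions at hindered secondary benzylic carbons, the second as a four-membered ring closure, which is why the aryl rings carry acyloxy and not alkoxy groups.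

From 11 to 9. The dimesylate comes from the anti diol 10, and 10 from the β-hydroxy ketone 9 by reduction of the carbonyl group. The 1,3-anti relationship is assigned to a hydroxyl-directed reduction. Because the central carbon ceases to be stereogenic in 10, the diastereomer ratio of 9 does not matter. A route through a 2-substituted 1,3-diaryl-1,3-diketone with two catalyst-controlled reductions was weighed and kept only as a fallback, since chloromethyl ethers tend to alkylate diketone enolates at oxygen and such diketones tend to stop after one transfer hydrogenation.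

From 9 to 5 and 7. The Ca–Cd bond is cut by an aldol disconnection into the ketone 5 and the aldehyde 7. This is the most convergent cut of the three-carbon chain. Both halves already carry the pivalates that the key step needs, so no protecting-group change lies between here and 11.

From 5 and 7 to 1, 4 and 6. In 5 the bond between the ketone α-carbon and the benzyloxymethyl carbon is cut, which leads to the silyl enol ether 3 and the chloromethyl ether 4; a silyl enol ether under Lewis acid catalysis guarantees mono-alkylation at carbon. 3 comes from 2 and that from 1 by pivaloylation; 7 comes from 6 in the same way.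

## Alternatives that were turned down

Alternative 1: Dewar lactone from a coumalate.
- Disconnection: the four ring carbons are taken from the pyranone ring of methyl coumalate A1. The two carboxyl carbons that become the pyranone attachment points are already in a 1,3-relationship; both aryl–ring bonds are made afterwards.
- Key step: irradiation of A1 causes a 4π electrocyclisation that joins C3 to C6 and gives the bicyclic Dewar lactone A2, a cyclobutene fused to a β-lactone.
- For it: one photochemical step from a commodity ester builds the four-membered ring with both carboxyl carbons in place, and the cyclobutene and the allylic lactone C–O bond are handles for carbon substituents.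
- Against it: A2 delivers none of the four stereocentres in final form. Both aryl groups must still be attached, each cis to one carboxyl group, trans to the other and trans to one another. Two stereocontrolled C–aryl bond formations on a crowded ring follow. A2 is also thermally fragile and must be made in dilute solution.
- Comparison: on ring construction this plan is stronger, one step against an eight-step sequence up to the ring closure. The chosen strategy offers in exchange that the ring-forming event itself installs both aryl groups and fixes their trans relationship by two inversions, leaving only the two epimerisable carboxyl-bearing carbons to adjust.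

Alternative 2: twofold directed C–H arylation.
- Disconnection: both aryl–ring bonds are cut, leading to the trans-cyclobutane-1,3-dicarboxamide A3 and two equivalents of the aryl iodide A4.
- Key step: Pd(OAc)2 with AgOAc arylates the two methylene carbons of A3, each 8-aminoquinoline amide steering palladation to a cis C–H bond of a neighbouring methylene, to give A5; no ring is formed.
- For it: the ring and both carboxyl carbons are bought ready-made, the cis relationship between an amide and the aryl group it introduces is enforced by the palladacycle, and the arylated core is reached in far fewer steps. On step economy this alternative is clearly stronger.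
- Against it: each amide has two neighbouring methylenes, and each methylene has a hydrogen cis to either amide. After the first arylation, the α pattern needs the second aryl group at the other methylene on the opposite face, directed by the second amide. The first amide can equally direct the second palladation to its own face, which gives the cis-diaryl isomer; only small steric differences separate the two paths, and double arylation by one amide is the normal course of such reactions. The two amides must then be cleaved from carbons flanked by two aryl groups, under forcing conditions on epimerisable centres.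
- Comparison: the chosen strategy is longer, but its trans-diaryl relationship follows from mechanism (two SN2 inversions on an anti precursor), not from a competition between two directing groups, and its carboxyl groups are free acids or simple esters throughout.

Alternative 3: twofold decarboxylative pyranonylation.
- Disconnection: the two ring–pyranone bonds (Ca–C6 and Cc–C6) are cut, leading to an α-truxillic acid and a halopyranone. The diacid A7 comes from solid-state [2+2] photodimerisation of the cinnamic acid A6.
- Key step: the bis(N-hydroxyphthalimide) ester A8 and the chloropyranone A9 are coupled twice under NiBr2(dme)/bipyridine catalysis with zinc or at a cathode. Each carboxyl group leaves as CO2 and the cyclobutyl radical is captured by nickel and joined to C6 of A9, giving A10.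
- For it: it is by far the shortest plan. The ring and all four stereocentres come from one photochemical step, and the pyranones are introduced intact. On step economy and convergence it is stronger than the chosen strategy.
- Against it: decarboxylation turns Ca and Cc, the centres that distinguish the target from its cis-1,3 isomer, into planar radicals. Each radical carbon has one aryl neighbour on each face, so the only bias is the remote substituent across the ring, and a mixture of 1,3-cis and 1,3-trans products is likely. The cyclobutyl radical can also open by β-scission to a styrene and a carboxyl-stabilised radical with relief of strain. A9, an electron-rich vinylogous acyl chloride, is an untried partner, and two couplings on one molecule multiply any loss.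
- Comparison: the chosen strategy gives up brevity. It offers that Cb and Cd are set by stereospecific ionic steps, that Ca and Cc are never radicals and stay correctable through enolates until the diacid stage, and that the pyranones are made by established acylation and lactonisation chemistry. It also does not depend on the crystal packing of a cinnamic acid.

Key step: step 8

## Route

Step 1
Reactants: 1 4′-hydroxyacetophenone
Product: 2 4-acetylphenyl pivalate
Conditions: PivCl, Et3N, DMAP (cat.), CH2Cl2, 0 °C → rt
Reagents that add atoms: pivaloyl chloride, CC(C)(C)C(Cl)=O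
Why: Acylation of the phenol under nucleophilic catalysis; the pivalate makes the aryl group electron-poorer than an ether would and is hindered enough to survive the enolate and malonate chemistry that follows.

Step 2
Reactants: 2 4-acetylphenyl pivalate
Product: 3 4-[1-(trimethylsilyloxy)ethenyl]phenyl pivalate
Conditions: TMSOTf, Et3N, CH2Cl2, 0 °C
Reagents that add atoms: trimethylsilyl trifluoromethanesulfonate, C[Si](C)(C)OS(=O)(=O)C(F)(F)F
Why: Soft enolisation of the methyl ketone with a silyl triflate and a tertiary amine gives the silyl enol ether without a strong base, so the aryl ester is not touched.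

Step 3
Reactants: 3 4-[1-(trimethylsilyloxy)ethenyl]phenyl pivalate; 4 benzyl chloromethyl ether
Product: 5 4-[3-(benzyloxy)propanoyl]phenyl pivalate
Conditions: ZnBr2 (10 mol %), CH2Cl2, 0 °C → rt
Reagents that add atoms: none
Why: Mukaiyama-type Lewis-acid-promoted alkylation: ZnBr2 ionises the α-chloro ether to an oxocarbenium ion that the silyl enol ether captures at carbon, which gives mono-C-alkylation only and avoids the O-alkylation that chloromethyl ethers show with metal enolates.

Step 4
Reactants: 6 4-hydroxybenzaldehyde
Product: 7 4-formylphenyl pivalate
Conditions: PivCl, Et3N, DMAP (cat.), CH2Cl2, 0 °C → rt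
Reagents that add atoms: pivaloyl chloride, CC(C)(C)C(Cl)=O
Why: Same phenol acylation as in step 1; the aldehyde is inert to the acid chloride and the amine.

Step 5
Reactants: 5 4-[3-(benzyloxy)propanoyl]phenyl pivalate; 7 4-formylphenyl pivalate
Product: 9 4-{(2S*,3S*)-2-[(benzyloxy)methyl]-3-hydroxy-3-[4-(pivaloyloxy)phenyl]propanoyl}phenyl pivalate (syn aldol; racemic; some anti isomer expected), via (Z)-dibutylboron enolate 8 (not isolated)
Conditions: Bu2BOTf, i-Pr2NEt, CH2Cl2, −78 → 0 °C; then 7, −78 → 0 °C; pH 7 buffer, MeOH, H2O2, 0 °C
Reagents that add atoms: none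
Why: Boron-mediated aldol addition: the (Z)-enolate adds to the aldehyde through a Zimmerman–Traxler chair to give mainly the syn aldol; the covalent boron enolate should not expel the β-benzyloxy group at low temperature, and the C2 configuration is of no consequence because that carbon stops being a stereocentre in 10.

Step 6
Reactants: 9 4-{(2S*,3S*)-2-[(benzyloxy)methyl]-3-hydroxy-3-[4-(pivaloyloxy)phenyl]propanoyl}phenyl pivalate
Product: 10 (1S*,3S*)-2-[(benzyloxy)methyl]-1,3-bis[4-(pivaloyloxy)phenyl]propane-1,3-diol (anti diol, racemic)
Conditions: Me4NBH(OAc)3, MeCN–AcOH, −30 → −20 °C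
Reagents that add atoms: none
Why: Evans–Saksena reduction: the hydroxyl exchanges an acetate on boron and the resulting alkoxyborohydride delivers hydride intramolecularly to the acid-activated ketone through a chair transition state, which sets the new carbinol anti to the existing one; with both carbinols of like configuration the central carbon is no longer stereogenic, so both aldol diastereomers converge on 10.

Step 7
Reactants: 10 (1S*,3S*)-2-[(benzyloxy)methyl]-1,3-bis[4-(pivaloyloxy)phenyl]propane-1,3-diol
Product: 11 (1S*,3S*)-2-[(benzyloxy)methyl]-1,3-bis[4-(pivaloyloxy)phenyl]propane-1,3-diyl dimethanesulfonate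
Conditions: MsCl, Et3N, CH2Cl2, −20 °C; cold work-up, used at once
Reagents that add atoms: methanesulfonyl chloride, CS(Cl)(=O)=O
Why: Sulfonylation of both secondary benzylic alcohols with retention at carbon, since only O–S bonds form; the acyloxy-substituted rings slow ionisation enough for the dimesylate to be handled cold and used without chromatography.

Step 8
Reactants: 11 (1S*,3S*)-2-[(benzyloxy)methyl]-1,3-bis[4-(pivaloyloxy)phenyl]propane-1,3-diyl dimethanesulfonate; 12 diallyl malonate
Product: 14 diallyl 3-[(benzyloxy)methyl]-trans-2,4-bis[4-(pivaloyloxy)phenyl]cyclobutane-1,1-dicarboxylate (racemic), via monoalkylated malonate mesylate 13 (not isolated)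
Conditions: NaH (2.1 equiv), THF–DMF, 0 → 45 °C, slow addition of 11
Reagents that add atoms: none
Why: This is the double alkylation of a malonate by a 1,3-bis-electrophile, the classical route to cyclobutane-1,1-dicarboxylates, applied here to two secondary benzylic centres. The sodium salt of 12 displaces one mesylate by SN2 with inversion (the two mesylates are diastereotopic, but either order leads to the same product); the substituted malonate 13 is deprotonated by the second equivalent of NaH and closes the ring by 4-exo-tet displacement of the second mesylate, again with inversion. The two new ring stereocentres Cb and Cd are each controlled by the configuration of the carbinol carbon they come from, so two inversions turn the anti relationship of 11 into the trans relationship of the aryl groups. Ca is not a stereocentre in 11 or in 14 and needs no control, and Cc is a symmetric quaternary carbon at this stage. The step needs substitution to win over ionisation, which would scramble Cb and Cd, and over elimination to the styrene: the pivaloyloxy groups make the benzylic positions poorer cation precursors than alkoxy groups would, Ca carries an ether and not a carbonyl so that no acidic hydrogen lies β to the leaving groups, and the nucleophile is a soft, weakly basic stabilised carbanion in a dipolar aprotic medium. Substitution on every chain carbon favours the folded conformation for ring closure, and slow addition of 11 keeps intermolecular second alkylation down.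

Step 9
Reactants: 14 diallyl 3-[(benzyloxy)methyl]-trans-2,4-bis[4-(pivaloyloxy)phenyl]cyclobutane-1,1-dicarboxylate
Product: 16 3-[(benzyloxy)methyl]-trans-2,4-bis[4-(pivaloyloxy)phenyl]cyclobutane-1-carboxylic acid (both C1 epimers), via cyclobutane-1,1-dicarboxylic acid 15 (not isolated)
Conditions: Pd(PPh3)4 (5 mol %), HCO2H, Et3N, 1,4-dioxane, rt then 100 °C
Reagents that add atoms: none
Why: Tsuji–Trost-type deallylation: zerovalent palladium ionises both allyl esters and formate reduces the π-allyl complexes to propene, leaving the malonic acid, which loses CO2 on heating; the conditions are neutral and free of hard nucleophiles, so the aryl pivalates and the benzyl ether should survive, and C1 is protonated without control because it is equilibrated in step 13.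

Step 10
Reactants: 16 3-[(benzyloxy)methyl]-trans-2,4-bis[4-(pivaloyloxy)phenyl]cyclobutane-1-carboxylic acid
Product: 17 3-(hydroxymethyl)-trans-2,4-bis[4-(pivaloyloxy)phenyl]cyclobutane-1-carboxylic acid (both C1 epimers)
Conditions: H2 (1 atm), Pd/C, EtOAc, rt
Reagents that add atoms: none
Why: Hydrogenolysis of the alkyl benzyl ether; aryl pivalates, the carboxylic acid and the arylcyclobutane are inert under these conditions, and the hydroxy acid is oxidised without delay so that the cis epimer has no time to lactonise.

Step 11
Reactants: 17 3-(hydroxymethyl)-trans-2,4-bis[4-(pivaloyloxy)phenyl]cyclobutane-1-carboxylic acid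
Product: 18 trans-2,4-bis[4-(pivaloyloxy)phenyl]cyclobutane-1,3-dicarboxylic acid (1,3-cis and 1,3-trans isomers)
Conditions: TEMPO (cat.), PhI(OAc)2, MeCN–H2O, rt
Reagents that add atoms: water, O
Why: Nitroxyl-catalysed oxidation takes the primary alcohol through the aldehyde hydrate to the acid under near-neutral conditions that leave the aryl esters and the α-stereocentres alone.

Step 12
Reactants: 18 trans-2,4-bis[4-(pivaloyloxy)phenyl]cyclobutane-1,3-dicarboxylic acid
Product: 20 dibenzyl trans-2,4-bis[4-(benzyloxy)phenyl]cyclobutane-1,3-dicarboxylate (1,3-cis and 1,3-trans isomers), via bisphenol diacid potassium salt 19 (not isolated)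
Conditions: K2CO3, MeOH, 50 °C; evaporate; BnBr, DMF, 60 °C
Reagents that add atoms: benzyl bromide, BrCc1ccccc1
Why: Methanolysis of the aryl pivalates, which have done their work after step 8, followed by Williamson O-alkylation of the phenoxides and carboxylates; benzyl ethers are chosen for the end game because they withstand acid chloride formation, DBU and methylation and come off by hydrogenolysis.

Step 13
Reactants: 20 dibenzyl trans-2,4-bis[4-(benzyloxy)phenyl]cyclobutane-1,3-dicarboxylate
Product: 21 dimethyl (1α,2α,3β,4β)-2,4-bis[4-(benzyloxy)phenyl]cyclobutane-1,3-dicarboxylate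
Conditions: NaOMe, MeOH–THF, 65 °C; crystallisation, mother liquor returned to the base
Reagents that add atoms: sodium methoxide in methanol, [Na+].[O-]C
Why: Alkoxide-mediated transesterification and enolate equilibration: both carboxyl-bearing carbons epimerise through their ester enolates while the aryl-bearing carbons cannot; the trans-1,3 (centrosymmetric) diester avoids the aligned ester dipoles and the three contiguous cis groups of its epimer and should be favoured, and as the more symmetrical isomer it should crystallise first.

Step 14
Reactants: 21 dimethyl (1α,2α,3β,4β)-2,4-bis[4-(benzyloxy)phenyl]cyclobutane-1,3-dicarboxylate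
Product: 22 (1α,2α,3β,4β)-2,4-bis[4-(benzyloxy)phenyl]cyclobutane-1,3-dicarboxylic acid
Conditions: LiOH, THF–MeOH–H2O, 50 °C; then aq. HCl
Reagents that add atoms: lithium hydroxide, [Li+].[OH-]
Why: Saponification; hydroxide adds to the ester carbonyl much faster than it enolises it, so the configuration set in step 13 should be retained.

Step 15
Reactants: 22 (1α,2α,3β,4β)-2,4-bis[4-(benzyloxy)phenyl]cyclobutane-1,3-dicarboxylic acid
Product: 24 dimethyl 5,5′-{(1α,2α,3β,4β)-2,4-bis[4-(benzyloxy)phenyl]cyclobutane-1,3-diyl}bis(3,5-dioxopentanoate), via diacid dichloride 23 (not isolated)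
Conditions: (COCl)2, DMF (cat.), CH2Cl2, 0 °C → rt; evaporate; 1-methoxy-1,3-bis(trimethylsilyloxy)buta-1,3-diene (2.5 equiv), CH2Cl2, −78 °C → rt; aq. HCl
Reagents that add atoms: 1-methoxy-1,3-bis(trimethylsilyloxy)buta-1,3-diene, C=C(O[Si](C)(C)C)C=C(OC)O[Si](C)(C)C
Why: The acid chloride is formed under base-free Vilsmeier catalysis, which avoids ketene formation and epimerisation; each of the two chlorocarbonyl groups then acylates the terminal carbon of one molecule of the bis(silyl enol ether), a masked acetoacetate dianion, in a Mukaiyama-type reaction without strong base, so two molecules of the diene are built into the product, and aqueous acid releases the 3,5-dioxo ester at both ends.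

Step 16
Reactants: 24 dimethyl 5,5′-{(1α,2α,3β,4β)-2,4-bis[4-(benzyloxy)phenyl]cyclobutane-1,3-diyl}bis(3,5-dioxopentanoate)
Product: 25 6,6′-{(1α,2α,3β,4β)-2,4-bis[4-(benzyloxy)phenyl]cyclobutane-1,3-diyl}bis(4-hydroxy-2H-pyran-2-one)
Conditions: DBU, toluene, rt → 60 °C; then aq. HCl
Reagents that add atoms: none
Why: Base-induced lactonisation of a 3,5-dioxo ester: the enol oxygen of the ring-attached ketone attacks the ester carbonyl and methanol is lost to give the 4-hydroxy-2-pyranone; the substrate is present as its stabilised enolate, so the ring C–H bonds are not deprotonated.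

Step 17
Reactants: 25 6,6′-{(1α,2α,3β,4β)-2,4-bis[4-(benzyloxy)phenyl]cyclobutane-1,3-diyl}bis(4-hydroxy-2H-pyran-2-one)
Product: 26 6,6′-{(1α,2α,3β,4β)-2,4-bis[4-(benzyloxy)phenyl]cyclobutane-1,3-diyl}bis(4-methoxy-2H-pyran-2-one)
Conditions: Me2SO4, K2CO3, acetone, 56 °C
Reagents that add atoms: dimethyl sulfate, COS(=O)(=O)OC
Why: O-Methylation of the vinylogous acid under conditions that favour the 4-methoxy-2-pyranone over the isomeric 2-methoxy-4-pyranone; carbonate is too weak to remove the ring C–H protons.

Step 18
Reactants: 26 6,6′-{(1α,2α,3β,4β)-2,4-bis[4-(benzyloxy)phenyl]cyclobutane-1,3-diyl}bis(4-methoxy-2H-pyran-2-one)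
Product: 27 6,6′-[(1α,2α,3β,4β)-2,4-bis(4-hydroxyphenyl)cyclobutane-1,3-diyl]bis(4-methoxy-2H-pyran-2-one) (CNP0273697.2)
Conditions: H2 (1 atm), Pd/C, EtOAc–THF, rt
Reagents that add atoms: none
Why: Hydrogenolysis of the two aryl benzyl ethers; the 4-methoxy-2-pyranone ring is a poor substrate for hydrogenation under these mild conditions, so the reaction is stopped once the benzyl groups are gone.

## Compound list

1 | 4′-hydroxyacetophenone | CC(=O)c1ccc(O)cc1 | starting material
2 | 4-acetylphenyl pivalate | CC(=O)c1ccc(OC(=O)C(C)(C)C)cc1 | intermediate
3 | 4-[1-(trimethylsilyloxy)ethenyl]phenyl pivalate | C=C(O[Si](C)(C)C)c1ccc(OC(=O)C(C)(C)C)cc1 | intermediate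
4 | benzyl chloromethyl ether | ClCOCc1ccccc1 | starting material
5 | 4-[3-(benzyloxy)propanoyl]phenyl pivalate | O=C(CCOCc1ccccc1)c1ccc(OC(=O)C(C)(C)C)cc1 | intermediate
6 | 4-hydroxybenzaldehyde | O=Cc1ccc(O)cc1 | starting material
7 | 4-formylphenyl pivalate | O=Cc1ccc(OC(=O)C(C)(C)C)cc1 | intermediate
8 | (Z)-dibutylboron enolate of 5 | CCCCB(CCCC)O/C(c1ccc(OC(=O)C(C)(C)C)cc1)=C\COCc1ccccc1 | intermediate (not isolated)
9 | 4-{(2S*,3S*)-2-[(benzyloxy)methyl]-3-hydroxy-3-[4-(pivaloyloxy)phenyl]propanoyl}phenyl pivalate (syn aldol, racemic) | O=C(c1ccc(OC(=O)C(C)(C)C)cc1)[C@@H](COCc1ccccc1)[C@H](O)c1ccc(OC(=O)C(C)(C)C)cc1 | intermediate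
10 | (1S*,3S*)-2-[(benzyloxy)methyl]-1,3-bis[4-(pivaloyloxy)phenyl]propane-1,3-diol (anti, racemic) | O[C@H](c1ccc(OC(=O)C(C)(C)C)cc1)C(COCc1ccccc1)[C@@H](c1ccc(OC(=O)C(C)(C)C)cc1)O | intermediate
11 | (1S*,3S*)-2-[(benzyloxy)methyl]-1,3-bis[4-(pivaloyloxy)phenyl]propane-1,3-diyl dimethanesulfonate | CS(=O)(=O)O[C@H](c1ccc(OC(=O)C(C)(C)C)cc1)C(COCc1ccccc1)[C@@H](c1ccc(OC(=O)C(C)(C)C)cc1)OS(C)(=O)=O | intermediate
12 | diallyl malonate | C=CCOC(=O)CC(=O)OCC=C | starting material
13 | diallyl 2-{2-[(benzyloxy)methyl]-3-(methanesulfonyloxy)-1,3-bis[4-(pivaloyloxy)phenyl]propyl}malonate (one mesylate displaced with inversion; central carbon left open because either mesylate may react first) | C=CCOC(=O)C(C(=O)OCC=C)[C@@H](c1ccc(OC(=O)C(C)(C)C)cc1)C(COCc1ccccc1)[C@@H](c1ccc(OC(=O)C(C)(C)C)cc1)OS(C)(=O)=O | intermediate (not isolated)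
14 | diallyl 3-[(benzyloxy)methyl]-trans-2,4-bis[4-(pivaloyloxy)phenyl]cyclobutane-1,1-dicarboxylate (racemic) | O(Cc1ccccc1)CC1[C@H](c2ccc(OC(=O)C(C)(C)C)cc2)C(C(=O)OCC=C)(C(=O)OCC=C)[C@H]1c1ccc(OC(=O)C(C)(C)C)cc1 | intermediate
15 | 3-[(benzyloxy)methyl]-trans-2,4-bis[4-(pivaloyloxy)phenyl]cyclobutane-1,1-dicarboxylic acid | O(Cc1ccccc1)CC1[C@H](c2ccc(OC(=O)C(C)(C)C)cc2)C(C(=O)O)(C(=O)O)[C@H]1c1ccc(OC(=O)C(C)(C)C)cc1 | intermediate (not isolated)
16 | 3-[(benzyloxy)methyl]-trans-2,4-bis[4-(pivaloyloxy)phenyl]cyclobutane-1-carboxylic acid (both C1 epimers) | O(Cc1ccccc1)CC1[C@H](c2ccc(OC(=O)C(C)(C)C)cc2)C(C(=O)O)[C@H]1c1ccc(OC(=O)C(C)(C)C)cc1 | intermediate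
17 | 3-(hydroxymethyl)-trans-2,4-bis[4-(pivaloyloxy)phenyl]cyclobutane-1-carboxylic acid (both C1 epimers) | OCC1[C@H](c2ccc(OC(=O)C(C)(C)C)cc2)C(C(=O)O)[C@H]1c1ccc(OC(=O)C(C)(C)C)cc1 | intermediate
18 | trans-2,4-bis[4-(pivaloyloxy)phenyl]cyclobutane-1,3-dicarboxylic acid (1,3-cis and 1,3-trans) | OC(=O)C1[C@H](c2ccc(OC(=O)C(C)(C)C)cc2)C(C(=O)O)[C@H]1c1ccc(OC(=O)C(C)(C)C)cc1 | intermediate
19 | trans-2,4-bis(4-hydroxyphenyl)cyclobutane-1,3-dicarboxylic acid (1,3-cis and 1,3-trans; present as its potassium salt) | OC(=O)C1[C@H](c2ccc(O)cc2)C(C(=O)O)[C@H]1c1ccc(O)cc1 | intermediate (not isolated)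
20 | dibenzyl trans-2,4-bis[4-(benzyloxy)phenyl]cyclobutane-1,3-dicarboxylate (1,3-cis and 1,3-trans) | O=C(OCc1ccccc1)C1[C@H](c2ccc(OCc3ccccc3)cc2)C(C(=O)OCc2ccccc2)[C@H]1c1ccc(OCc2ccccc2)cc1 | intermediate
21 | dimethyl (1α,2α,3β,4β)-2,4-bis[4-(benzyloxy)phenyl]cyclobutane-1,3-dicarboxylate | COC(=O)[C@H]1[C@H](c2ccc(OCc3ccccc3)cc2)[C@H](C(=O)OC)[C@H]1c1ccc(OCc2ccccc2)cc1 | intermediate
22 | (1α,2α,3β,4β)-2,4-bis[4-(benzyloxy)phenyl]cyclobutane-1,3-dicarboxylic acid | OC(=O)[C@H]1[C@H](c2ccc(OCc3ccccc3)cc2)[C@H](C(=O)O)[C@H]1c1ccc(OCc2ccccc2)cc1 | intermediate
23 | (1α,2α,3β,4β)-2,4-bis[4-(benzyloxy)phenyl]cyclobutane-1,3-dicarbonyl dichloride | ClC(=O)[C@H]1[C@H](c2ccc(OCc3ccccc3)cc2)[C@H](C(Cl)=O)[C@H]1c1ccc(OCc2ccccc2)cc1 | intermediate (not isolated)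
24 | dimethyl 5,5′-{(1α,2α,3β,4β)-2,4-bis[4-(benzyloxy)phenyl]cyclobutane-1,3-diyl}bis(3,5-dioxopentanoate) | COC(=O)CC(=O)CC(=O)[C@H]1[C@H](c2ccc(OCc3ccccc3)cc2)[C@H](C(=O)CC(=O)CC(=O)OC)[C@H]1c1ccc(OCc2ccccc2)cc1 | intermediate
25 | 6,6′-{(1α,2α,3β,4β)-2,4-bis[4-(benzyloxy)phenyl]cyclobutane-1,3-diyl}bis(4-hydroxy-2H-pyran-2-one) | Oc1cc(=O)oc([C@H]2[C@H](c3ccc(OCc4ccccc4)cc3)[C@H](c3cc(O)cc(=O)o3)[C@H]2c2ccc(OCc3ccccc3)cc2)c1 | intermediate
26 | 6,6′-{(1α,2α,3β,4β)-2,4-bis[4-(benzyloxy)phenyl]cyclobutane-1,3-diyl}bis(4-methoxy-2H-pyran-2-one) | COc1cc(=O)oc([C@H]2[C@H](c3ccc(OCc4ccccc4)cc3)[C@H](c3cc(OC)cc(=O)o3)[C@H]2c2ccc(OCc3ccccc3)cc2)c1 | intermediate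
27 | 6,6′-[(1α,2α,3β,4β)-2,4-bis(4-hydroxyphenyl)cyclobutane-1,3-diyl]bis(4-methoxy-2H-pyran-2-one) | COc1cc(=O)oc([C@H]2[C@H](c3ccc(O)cc3)[C@H](c3cc(OC)cc(=O)o3)[C@H]2c2ccc(O)cc2)c1 | target

## Step count and least certain steps

Total step count: 18 steps. Longest linear sequence: 17 steps (steps 1–3 and 5–18; step 4 is the one-step branch to 7).

Step 8 (key step). The most likely failure is that substitution at the hindered, β-branched secondary benzylic carbons is outrun by ionisation or elimination. Loss of a mesylate before the nucleophile arrives would scramble the Cb/Cd configuration or give the conjugated styrene. The slow four-membered ring closure also leaves time for a second malonate to attack 13 or for the malonate anion to attack an aryl pivalate. Fallback: the same bonds are made from a cyclic sulfate, in which the second leaving group exists only after the first C–C bond has formed. Diol 10 is converted with SOCl2/Et3N into the cyclic sulfite 5-[(benzyloxy)methyl]-4,6-bis[4-(pivaloyloxy)phenyl]-1,3,2-dioxathiane 2-oxide F1. Oxidation with NaIO4 and catalytic RuCl3 gives the cyclic sulfate 5-[(benzyloxy)methyl]-4,6-bis[4-(pivaloyloxy)phenyl]-1,3,2-dioxathiane 2,2-dioxide F2. The sodium salt of 12 opens F2 with inversion to a sulfate monoester, and a second equivalent of NaH closes the ring by displacement of sulfate with inversion to give 14, where the fallback rejoins the route.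

Step 6. The risk is incomplete 1,3-anti selectivity. The aryl ketone is less electrophilic than the alkyl ketones for which the directed reduction is best known, and one of the two aldol diastereomers must place its benzyloxymethyl group axially in the chair transition state. Any syn diol would end up as a cis-diaryl cyclobutane. Fallback (catalyst control in place of substrate-directed delivery): 9 is oxidised with Dess–Martin periodinane to the diketone 2-[(benzyloxy)methyl]-1,3-bis[4-(pivaloyloxy)phenyl]propane-1,3-dione F3. Both carbonyl groups are then reduced by transfer hydrogenation with RuCl(p-cymene)[(S,S)-TsDPEN] in HCO2H/Et3N. The catalyst imposes the same absolute sense at both carbinols, which is the anti diol 10 (now enantioenriched, which is of no consequence).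

Step 13. The risk is that the equilibrium does not lie far enough on the side of 21. The two epimers have the same number of cis vicinal contacts and differ only across the ring, so the energy gap may be small and the cis-1,3 diester may persist. Fallback (chemical separation in place of thermodynamic funnelling): the equilibrated ester mixture from 20 is saponified as in step 14 to a mixture of 22 and its epimer, (1α,2α,3α,4β)-2,4-bis[4-(benzyloxy)phenyl]cyclobutane-1,3-dicarboxylic acid F4. Dehydration with DCC in THF converts only F4, whose carboxyl groups are on the same face, into the bridged anhydride 6,7-bis[4-(benzyloxy)phenyl]-3-oxabicyclo[3.1.1]heptane-2,4-dione F5. 22 cannot form a monomeric anhydride and is extracted into aqueous NaHCO3, where the fallback returns to the route at 22. F5 is opened with NaOMe in MeOH and goes back into the equilibration.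

Step 15. The risk is incomplete twofold acylation. Each acid chloride sits on a ring carbon flanked by two aryl-bearing carbons, the silyl dienol ether is a weak nucleophile, and prolonged reaction invites loss of HCl to a ketene, which would erase the Ca/Cc configuration. Fallback (acylketene route in place of the dioxo ester): 22 is activated with carbonyldiimidazole to the bis(acyl imidazole) (1α,2α,3β,4β)-2,4-bis[4-(benzyloxy)phenyl]cyclobutane-1,3-diylbis(imidazol-1-ylmethanone) F6. F6 acylates the lithium dienolate of 2,2,6-trimethyl-4H-1,3-dioxin-4-one (LiN(SiMe3)2, THF, −78 °C) to give the bis(dioxinone) 6,6′-{(1α,2α,3β,4β)-2,4-bis[4-(benzyloxy)phenyl]cyclobutane-1,3-diylbis(2-oxoethane-2,1-diyl)}bis(2,2-dimethyl-4H-1,3-dioxin-4-one) F7. Heating F7 in toluene expels acetone, and the acylketenes cyclise onto the neighbouring ketone enols to give 25 directly.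

Step 5. The risk is β-elimination of the benzyloxy group from the enolate of 5 (an E1cB process that gives the aryl vinyl ketone) or partial loss of a pivalate during the oxidative work-up. Fallback (Lewis-acid aldol in place of the boron enolate): 5 is converted with TMSOTf/Et3N into its silyl enol ether 4-[(Z)-3-(benzyloxy)-1-(trimethylsilyloxy)prop-1-en-1-yl]phenyl pivalate F8. F8 adds to 7 under BF3·OEt2 at −78 °C (Mukaiyama aldol) to give 9; the diastereomer ratio is again irrelevant.

## Further compounds

F1 | step 8 | 5-[(benzyloxy)methyl]-4,6-bis[4-(pivaloyloxy)phenyl]-1,3,2-dioxathiane 2-oxide (4S*,6S*) | O=S1O[C@H](c2ccc(OC(=O)C(C)(C)C)cc2)C(COCc2ccccc2)[C@@H](c2ccc(OC(=O)C(C)(C)C)cc2)O1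
F2 | step 8 | 5-[(benzyloxy)methyl]-4,6-bis[4-(pivaloyloxy)phenyl]-1,3,2-dioxathiane 2,2-dioxide (4S*,6S*) | O=S1(=O)O[C@H](c2ccc(OC(=O)C(C)(C)C)cc2)C(COCc2ccccc2)[C@@H](c2ccc(OC(=O)C(C)(C)C)cc2)O1
F3 | step 6 | 2-[(benzyloxy)methyl]-1,3-bis[4-(pivaloyloxy)phenyl]propane-1,3-dione | O=C(c1ccc(OC(=O)C(C)(C)C)cc1)C(COCc1ccccc1)C(=O)c1ccc(OC(=O)C(C)(C)C)cc1
F4 | step 13 | (1α,2α,3α,4β)-2,4-bis[4-(benzyloxy)phenyl]cyclobutane-1,3-dicarboxylic acid | OC(=O)[C@@H]1[C@H](c2ccc(OCc3ccccc3)cc2)[C@H](C(=O)O)[C@H]1c1ccc(OCc2ccccc2)cc1
F5 | step 13 | 6,7-bis[4-(benzyloxy)phenyl]-3-oxabicyclo[3.1.1]heptane-2,4-dione (aryl groups trans) | O=C1OC(=O)[C@@H]2[C@H](c3ccc(OCc4ccccc4)cc3)[C@H]1[C@H]2c1ccc(OCc2ccccc2)cc1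
F6 | step 15 | (1α,2α,3β,4β)-2,4-bis[4-(benzyloxy)phenyl]cyclobutane-1,3-diylbis(imidazol-1-ylmethanone) | O=C([C@H]1[C@H](c2ccc(OCc3ccccc3)cc2)[C@H](C(=O)n2ccnc2)[C@H]1c1ccc(OCc2ccccc2)cc1)n1ccnc1
F7 | step 15 | 6,6′-{(1α,2α,3β,4β)-2,4-bis[4-(benzyloxy)phenyl]cyclobutane-1,3-diylbis(2-oxoethane-2,1-diyl)}bis(2,2-dimethyl-4H-1,3-dioxin-4-one) | CC1(C)OC(CC(=O)[C@H]2[C@H](c3ccc(OCc4ccccc4)cc3)[C@H](C(=O)CC3=CC(=O)OC(C)(C)O3)[C@H]2c2ccc(OCc3ccccc3)cc2)=CC(=O)O1
F8 | step 5 | 4-[(Z)-3-(benzyloxy)-1-(trimethylsilyloxy)prop-1-en-1-yl]phenyl pivalate | C[Si](C)(C)O/C(c1ccc(OC(=O)C(C)(C)C)cc1)=C\COCc1ccccc1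
A1 | alternative 1 | methyl coumalate (methyl 2-oxo-2H-pyran-5-carboxylate) | COC(=O)c1coc(=O)cc1
A2 | alternative 1 | methyl 3-oxo-2-oxabicyclo[2.2.0]hex-5-ene-6-carboxylate (racemic) | O=C1O[C@@H]2[C@H]1C=C2C(=O)OC
A3 | alternative 2 | trans-N1,N3-di(quinolin-8-yl)cyclobutane-1,3-dicarboxamide | O=C(Nc1cccc2cccnc12)[C@H]1C[C@H](C(=O)Nc2cccc3cccnc23)C1
A4 | alternative 2 | 1-(benzyloxy)-4-iodobenzene | Ic1ccc(OCc2ccccc2)cc1
A5 | alternative 2 | (1α,2α,3β,4β)-2,4-bis[4-(benzyloxy)phenyl]-N1,N3-di(quinolin-8-yl)cyclobutane-1,3-dicarboxamide | O=C(Nc1cccc2cccnc12)[C@H]1[C@H](c2ccc(OCc3ccccc3)cc2)[C@H](C(=O)Nc2cccc3cccnc23)[C@H]1c1ccc(OCc2ccccc2)cc1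
A6 | alternative 3 | (E)-4-acetoxycinnamic acid | CC(=O)Oc1ccc(/C=C/C(=O)O)cc1
A7 | alternative 3 | (1α,2α,3β,4β)-2,4-bis(4-acetoxyphenyl)cyclobutane-1,3-dicarboxylic acid | OC(=O)[C@H]1[C@H](c2ccc(OC(C)=O)cc2)[C@H](C(=O)O)[C@H]1c1ccc(OC(C)=O)cc1
A8 | alternative 3 | bis(1,3-dioxoisoindolin-2-yl) (1α,2α,3β,4β)-2,4-bis(4-acetoxyphenyl)cyclobutane-1,3-dicarboxylate | O=C(ON1C(=O)c2ccccc2C1=O)[C@H]1[C@H](c2ccc(OC(C)=O)cc2)[C@H](C(=O)ON2C(=O)c3ccccc3C2=O)[C@H]1c1ccc(OC(C)=O)cc1
A9 | alternative 3 | 6-chloro-4-methoxy-2H-pyran-2-one | COc1cc(=O)oc(Cl)c1
A10 | alternative 3 | 6,6′-[(1α,2α,3β,4β)-2,4-bis(4-acetoxyphenyl)cyclobutane-1,3-diyl]bis(4-methoxy-2H-pyran-2-one) | COc1cc(=O)oc([C@H]2[C@H](c3ccc(OC(C)=O)cc3)[C@H](c3cc(OC)cc(=O)o3)[C@H]2c2ccc(OC(C)=O)cc2)c1
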